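Prostanoid numbering is used (C1 ester carbon; five-membered ring C8–C12). The ring is cut on both sides of its cis C10=C11 vinylene, which sits between the tertiary carbinol C12 and the ketone C9. What remains is an acyclic (Z)-alkylidene β-keto ester that already holds every other carbon, the 7Z and 5E olefins and C4, plus a cis-vinylene 1,2-dianion equivalent. In one flask the first alkenyl anion adds to the C12 ketone and the second, set free by tin–lithium exchange, attacks the C9 ester, so that the ring closes and the chiral ester alcohol that steers the C12 addition is expelled. Bromine enters at C10 afterwards by way of the 10,11-epoxide.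

Key step: step 11

Assumption: 8-phenylmenthol is taken to shield one ketone face (π-stacking model of its enoates), with the face chosen by the auxiliary enantiomer.

Step 1
Reactants: 1 (3Z,6Z)-nona-3,6-dien-1-ol
Product: 3 (3Z,6Z)-nona-3,6-dienoic acid, via aldehyde 2 (not isolated)
Conditions: (2,2,6,6-tetramethylpiperidin-1-yl)oxyl (10 mol %), PhI(OAc)2, MeCN/aq. pH 7 buffer, 0 °C to rt
Reagents that add atoms: water, O
Why: Oxoammonium oxidation takes the primary alcohol through the aldehyde hydrate to the acid under near-neutral conditions that should leave the skipped Z,Z-diene unconjugated.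

Step 2
Reactants: 3 (3Z,6Z)-nona-3,6-dienoic acid; 4 Meldrum's acid (2,2-dimethyl-1,3-dioxane-4,6-dione)
Product: 5 5-[(3Z,6Z)-1-hydroxynona-3,6-dien-1-ylidene]-2,2-dimethyl-1,3-dioxane-4,6-dione
Conditions: N,N'-dicyclohexylcarbodiimide, 4-(dimethylamino)pyridine, CH2Cl2, −10 to 0 °C
Reagents that add atoms: none
Why: Carbodiimide activation and C-acylation of Meldrum's acid gives the enol-stabilised acyl derivative at a temperature where the 3Z double bond should not migrate.

Step 3
Reactants: 5 acyl Meldrum's acid; 6 8-phenylmenthol (whichever enantiomer leads to 12R in step 11)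
Product: 8 8-phenylmenthyl (5Z,8Z)-3-oxoundeca-5,8-dienoate, via acylketene 7 (not isolated)
Conditions: toluene, 85 °C
Reagents that add atoms: none
Why: Thermal loss of acetone and CO2 gives an acylketene that the hindered alcohol traps to the β-keto ester without any base.

Step 4
Reactants: 9 methyl 5-bromo-4-oxopentanoate
Product: 11 methyl 4-oxo-5-(triphenyl-λ5-phosphanylidene)pentanoate, via phosphonium bromide 10 (not isolated)
Conditions: PPh3, toluene, rt; then aq. Na2CO3, CH2Cl2
Reagents that add atoms: triphenylphosphine, c1ccc(cc1)P(c1ccccc1)c1ccccc1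
Why: SN2 alkylation of the phosphine by the α-bromo ketone and deprotonation give the stabilised acylmethylene ylide.

Step 5
Reactants: 11 ylide; 12 2,2-dimethoxyacetaldehyde
Product: 13 methyl (E)-7,7-dimethoxy-4-oxohept-5-enoate
Conditions: CH2Cl2, rt
Reagents that add atoms: none
Why: Wittig reaction of the stabilised ylide should give the E-enone, which sets the 5E double bond.

Step 6
Reactants: 13 methyl (E)-7,7-dimethoxy-4-oxohept-5-enoate
Product: 14 methyl (S,E)-4-hydroxy-7,7-dimethoxyhept-5-enoate
Conditions: (R)-1-methyl-3,3-diphenyltetrahydro-1H,3H-pyrrolo[1,2-c][1,3,2]oxazaborole (10 mol %), catecholborane, toluene, −78 °C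
Reagents that add atoms: none
Why: Corey–Bakshi–Shibata reduction, in which the alkenyl group acts as the large substituent so that the (R)-catalyst should deliver hydride to give the 4S allylic alcohol.

Step 7
Reactants: 14 methyl (S,E)-4-hydroxy-7,7-dimethoxyhept-5-enoate
Product: 15 methyl (S,E)-4-[(tert-butyldimethylsilyl)oxy]-7,7-dimethoxyhept-5-enoate
Conditions: TBSCl, imidazole, DMF, 0 °C, on the crude alcohol
Reagents that add atoms: tert-butyldimethylsilyl chloride, CC(C)(C)[Si](C)(C)Cl
Why: Silylation of the secondary alcohol prevents lactonisation onto the methyl ester and masks the hydroxyl for the organolithium step.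

Step 8
Reactants: 15 silyl ether acetal
Product: 16 methyl (S,E)-4-[(tert-butyldimethylsilyl)oxy]-7-oxohept-5-enoate
Conditions: pyridinium p-toluenesulfonate, acetone/H2O, rt
Reagents that add atoms: water, O
Why: Mild acid hydrolysis of the allylic dimethyl acetal should free the E-enal while the silyl ether survives.

Step 9
Reactants: 8 8-phenylmenthyl β-keto ester; 16 enal
Product: 17 1-(8-phenylmenthyl) 8-methyl (2Z,4E,6S)-6-[(tert-butyldimethylsilyl)oxy]-2-[(3Z,6Z)-nona-3,6-dienoyl]octa-2,4-dienedioate
Conditions: TiCl4, pyridine, THF, −10 to 0 °C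
Reagents that add atoms: none
Why: Knoevenagel condensation, in which the isomer with the planar ester cis and the bulkier acyl group trans to the dienyl chain (2Z, the later 7Z) is expected to predominate and is separated from the minor isomer.

Step 10
Reactants: 18 acetylene
Product: 19 (Z)-1,2-bis(trimethylstannyl)ethene
Conditions: Me3SnSnMe3, Pd(PPh3)4 (1 mol %), dioxane, 60 °C
Reagents that add atoms: hexamethyldistannane, C[Sn](C)(C)[Sn](C)(C)C
Why: Palladium-catalysed syn-distannation of the alkyne places both tin atoms cis, which the later ring closure requires.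

Step 11
Reactants: 17 (Z)-alkylidene keto diester; 19 (Z)-1,2-bis(trimethylstannyl)ethene
Product: 22 methyl (4S,5E,7Z,12R,14Z,17Z)-4-[(tert-butyldimethylsilyl)oxy]-12-hydroxy-9-oxoprosta-5,7,10,14,17-pentaenoate, via alkenyllithium 20 (not isolated), via stannyl carbinol 21 (not isolated)
Conditions: 19, MeLi (1.05 equiv), THF, −78 °C; then 17, Et2O/THF, −100 °C; then MeLi (1.1 equiv), −100 to −78 °C; AcOH, −78 °C
Reagents that add atoms: none
Why: Alkenyllithium 20 (from 19 by tin–lithium exchange) adds 1,2 to the C12 ketone, the most electrophilic carbonyl of 17, and a second exchange on the cis-stannane 21 gives a C10 alkenyllithium that attacks the C9 ester and expels lithium 8-phenylmentholate; the closest known type is the use of cis-2-stannylvinyl anions as bifunctional annulation reagents followed by a Parham-type anionic cyclisation. The ring closes in the 5-exo-trig mode at the ester carbonyl, the 5-endo attack on C7 being disfavoured, and closure is possible only because tin and C12 are cis in 21. The new C12 stereocentre is controlled by the 8-phenylmenthyl ester: lithium bridges the C9 and C12 carbonyl oxygens and holds them coplanar with the dienoate, the phenyl ring stacks over one face of this chelate, and the alkenyl group should enter from the open face to give 12R with the appropriate enantiomer of the auxiliary. The step needs 1,2- over 1,4- and 1,6-addition, which the hard alkenyllithium, the ether solvent and −100 °C should favour, and it needs exchange at tin to be faster than attack of MeLi on the esters, which is usual for trimethylstannylalkenes. The 7Z geometry is carried over from 17 because C7=C8 stays a double bond throughout.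

Step 12
Reactants: 22 dienone
Product: 23 methyl (4S,5E,7Z,10S,11R,12S,14Z,17Z)-4-[(tert-butyldimethylsilyl)oxy]-10,11-epoxy-12-hydroxy-9-oxoprosta-5,7,14,17-tetraenoate
Conditions: 30 % H2O2, NaOH (0.3 equiv), MeOH, −20 °C, dark
Reagents that add atoms: hydrogen peroxide, OO
Why: Weitz–Scheffer epoxidation, in which hydroperoxide should add to the unhindered endocyclic C11 and not to the exocyclic dienone or the isolated olefins, closing cis to the 12-OH (this stereochemistry is lost in step 13).

Step 13
Reactants: 23 epoxy ketone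
Product: 26 methyl (4S,5E,7Z,12R,14Z,17Z)-10-bromo-4-[(tert-butyldimethylsilyl)oxy]-12-hydroxy-9-oxoprosta-5,7,10,14,17-pentaenoate, via bromohydrin 24 (not isolated), via mesylate 25 (not isolated)
Conditions: MgBr2·OEt2, Et2O, −20 to 0 °C; then MsCl, Et3N, CH2Cl2, 0 °C
Reagents that add atoms: magnesium bromide, [Mg+2].[Br-].[Br-]
Why: Bromide opens the α,β-epoxy ketone at C10 (SN2 next to the carbonyl, away from the quaternary C12) and E1cB loss of the activated C11 oxygen restores the C10=C11 double bond, now carrying bromine.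

Step 14
Reactants: 26 bromo dienone silyl ether
Product: 27 methyl (4S,5E,7Z,12R,14Z,17Z)-10-bromo-4,12-dihydroxy-9-oxoprosta-5,7,10,14,17-pentaenoate
Conditions: HF·pyridine, pyridine/THF, 0 °C
Reagents that add atoms: none
Why: Buffered fluoride cleavage of the secondary silyl ether should be mild enough for the bromodienone, the tertiary allylic alcohol and the γ-hydroxy ester.

Compound list
1 | (3Z,6Z)-nona-3,6-dien-1-ol | CC/C=C\C/C=C\CCO | starting material
2 | (3Z,6Z)-nona-3,6-dienal | CC/C=C\C/C=C\CC=O | intermediate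
3 | (3Z,6Z)-nona-3,6-dienoic acid | CC/C=C\C/C=C\CC(=O)O | intermediate
4 | Meldrum's acid (2,2-dimethyl-1,3-dioxane-4,6-dione) | CC1(C)OC(=O)CC(=O)O1 | starting material
5 | 5-[(3Z,6Z)-1-hydroxynona-3,6-dien-1-ylidene]-2,2-dimethyl-1,3-dioxane-4,6-dione | CC/C=C\C/C=C\CC(O)=C1C(=O)OC(C)(C)OC1=O | intermediate
6 | 5-methyl-2-(2-phenylpropan-2-yl)cyclohexan-1-ol, 8-phenylmenthol (one enantiomer; auxiliary stereochemistry not shown here or in its esters) | CC(C)(c1ccccc1)C1CCC(C)CC1O | starting material
7 | (5Z,8Z)-3-oxoundeca-1,5,8-trien-1-one (acylketene) | CC/C=C\C/C=C\CC(=O)C=C=O | intermediate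
8 | 8-phenylmenthyl (5Z,8Z)-3-oxoundeca-5,8-dienoate | CC(C)(c1ccccc1)C1CCC(C)CC1OC(=O)CC(=O)C/C=C\C/C=C\CC | intermediate
9 | methyl 5-bromo-4-oxopentanoate | COC(=O)CCC(=O)CBr | starting material
10 | (5-methoxy-2,5-dioxopentyl)triphenylphosphonium bromide | [Br-].COC(=O)CCC(=O)C[P+](c1ccccc1)(c1ccccc1)c1ccccc1 | intermediate
11 | methyl 4-oxo-5-(triphenyl-λ5-phosphanylidene)pentanoate | COC(=O)CCC(=O)C=P(c1ccccc1)(c1ccccc1)c1ccccc1 | intermediate
12 | 2,2-dimethoxyacetaldehyde | COC(OC)C=O | starting material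
13 | methyl (E)-7,7-dimethoxy-4-oxohept-5-enoate | COC(=O)CCC(=O)/C=C/C(OC)OC | intermediate
14 | methyl (S,E)-4-hydroxy-7,7-dimethoxyhept-5-enoate | COC(OC)/C=C/[C@@H](O)CCC(=O)OC | intermediate
15 | methyl (S,E)-4-[(tert-butyldimethylsilyl)oxy]-7,7-dimethoxyhept-5-enoate | COC(OC)/C=C/[C@@H](O[Si](C)(C)C(C)(C)C)CCC(=O)OC | intermediate
16 | methyl (S,E)-4-[(tert-butyldimethylsilyl)oxy]-7-oxohept-5-enoate | O=C/C=C/[C@@H](O[Si](C)(C)C(C)(C)C)CCC(=O)OC | intermediate
17 | 1-(8-phenylmenthyl) 8-methyl (2Z,4E,6S)-6-[(tert-butyldimethylsilyl)oxy]-2-[(3Z,6Z)-nona-3,6-dienoyl]octa-2,4-dienedioate | CC(C)(c1ccccc1)C1CCC(C)CC1OC(=O)/C(C(=O)C/C=C\C/C=C\CC)=C\C=C\[C@@H](O[Si](C)(C)C(C)(C)C)CCC(=O)OC | intermediate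
18 | acetylene | C#C | starting material
19 | (Z)-1,2-bis(trimethylstannyl)ethene | C[Sn](C)(C)/C=C\[Sn](C)(C)C | intermediate
20 | [(Z)-2-(trimethylstannyl)ethenyl]lithium | [Li]/C=C\[Sn](C)(C)C | intermediate
21 | 1-(8-phenylmenthyl) 8-methyl (2Z,4E,6S)-6-[(tert-butyldimethylsilyl)oxy]-2-[(1Z,3R,5Z,8Z)-3-hydroxy-1-(trimethylstannyl)undeca-1,5,8-trien-3-yl]octa-2,4-dienedioate (formed as its lithium alkoxide) | CC(C)(c1ccccc1)C1CCC(C)CC1OC(=O)/C(=C\C=C\[C@@H](O[Si](C)(C)C(C)(C)C)CCC(=O)OC)[C@@](O)(C/C=C\C/C=C\CC)/C=C\[Sn](C)(C)C | intermediate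
22 | methyl (4S,5E,7Z,12R,14Z,17Z)-4-[(tert-butyldimethylsilyl)oxy]-12-hydroxy-9-oxoprosta-5,7,10,14,17-pentaenoate | CC/C=C\C/C=C\C[C@@]1(O)C=CC(=O)/C1=C\C=C\[C@@H](O[Si](C)(C)C(C)(C)C)CCC(=O)OC | intermediate
23 | methyl (4S,5E,7Z,10S,11R,12S,14Z,17Z)-4-[(tert-butyldimethylsilyl)oxy]-10,11-epoxy-12-hydroxy-9-oxoprosta-5,7,14,17-tetraenoate (epoxide cis to 12-OH) | CC/C=C\C/C=C\C[C@@]1(O)[C@@H]2O[C@@H]2C(=O)/C1=C\C=C\[C@@H](O[Si](C)(C)C(C)(C)C)CCC(=O)OC | intermediate
24 | methyl (4S,5E,7Z,10R,11S,12S,14Z,17Z)-10-bromo-4-[(tert-butyldimethylsilyl)oxy]-11,12-dihydroxy-9-oxoprosta-5,7,14,17-tetraenoate (formed as its magnesium alkoxide) | CC/C=C\C/C=C\C[C@@]1(O)[C@H](O)[C@@H](Br)C(=O)/C1=C\C=C\[C@@H](O[Si](C)(C)C(C)(C)C)CCC(=O)OC | intermediate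
25 | 11-O-methanesulfonyl derivative of 24 | CC/C=C\C/C=C\C[C@@]1(O)[C@H](OS(C)(=O)=O)[C@@H](Br)C(=O)/C1=C\C=C\[C@@H](O[Si](C)(C)C(C)(C)C)CCC(=O)OC | intermediate
26 | methyl (4S,5E,7Z,12R,14Z,17Z)-10-bromo-4-[(tert-butyldimethylsilyl)oxy]-12-hydroxy-9-oxoprosta-5,7,10,14,17-pentaenoate | CC/C=C\C/C=C\C[C@@]1(O)C=C(Br)C(=O)/C1=C\C=C\[C@@H](O[Si](C)(C)C(C)(C)C)CCC(=O)OC | intermediate
27 | methyl (4S,5E,7Z,12R,14Z,17Z)-10-bromo-4,12-dihydroxy-9-oxoprosta-5,7,10,14,17-pentaenoate | CC/C=C\C/C=C\C[C@@]1(O)C=C(Br)C(=O)/C1=C\C=C\[C@@H](O)CCC(=O)OC | target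

Total step count: 14. Longest linear sequence: 10 steps (steps 4 to 9, then 11 to 14).

Steps most likely to fail

Step 11. The alkenyllithium may add in the conjugate sense (1,4 or 1,6) to the dienyl keto ester, and the auxiliary may give too little facial bias at the C12 ketone. The fallback splits the annulation into known separate operations. It sets out from 17 and 19: the organocerium reagent made from 20 and CeCl3 (THF, −78 °C) should add only 1,2 to the ketone, and the stannyl carbinol 21 is isolated, where a C12 epimer can be removed by chromatography because it is a diastereomer. Iodine (CH2Cl2, 0 °C) then replaces tin with retention to give the (Z)-iodoalkenyl carbinol F1. Treatment with t-BuLi (2.1 equiv, THF/Et2O/pentane, −100 °C) effects iodine–lithium exchange and Parham-type cyclisation onto the C9 ester, and the route is rejoined at 22.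

Step 13. During epoxide opening and elimination the Lewis acid may ionise the tertiary allylic alcohol, or reversible bromide addition may turn the C7=C8 bond from Z to E. The fallback brings bromine in through tin and makes steps 12 and 13 unnecessary. It sets out from 22: pyridine-mediated α-iodination (I2, pyridine, CCl4, 0 °C) gives the 10-iodo dienone F3. Stannylation with Me3SnSnMe3 and Pd(PPh3)4 (toluene, 60 °C) gives the 10-trimethylstannyl dienone F4. N-Bromosuccinimide (THF, −20 °C) then cleaves the carbon–tin bond in preference to the olefins, and the route is rejoined at 26.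

Step 9. Under titanium tetrachloride and pyridine the C14 double bond may move into conjugation with the ketone, and the E/Z ratio at the new double bond may be poor. The fallback replaces the condensation by a low-temperature aldol and a separate elimination. It sets out from 8 and 16: soft enolisation (MgBr2·OEt2, Et3N, CH2Cl2, −20 °C) gives the aldol adduct F2 as a mixture at the two new carbinol and methine centres. Mesylation and elimination (MsCl, Et3N, 0 °C) then return to 17, again after separation of the geometric isomers.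

Further compounds
F1 | step 11 | 1-(8-phenylmenthyl) 8-methyl (2Z,4E,6S)-6-[(tert-butyldimethylsilyl)oxy]-2-[(1Z,3R,5Z,8Z)-3-hydroxy-1-iodoundeca-1,5,8-trien-3-yl]octa-2,4-dienedioate | CC(C)(c1ccccc1)C1CCC(C)CC1OC(=O)/C(=C\C=C\[C@@H](O[Si](C)(C)C(C)(C)C)CCC(=O)OC)[C@@](O)(C/C=C\C/C=C\CC)/C=C\I
F2 | step 9 | 1-(8-phenylmenthyl) 8-methyl (4E,6S)-6-[(tert-butyldimethylsilyl)oxy]-3-hydroxy-2-[(3Z,6Z)-nona-3,6-dienoyl]oct-4-enedioate (mixture at C2 and C3) | CC(C)(c1ccccc1)C1CCC(C)CC1OC(=O)C(C(=O)C/C=C\C/C=C\CC)C(O)/C=C/[C@@H](O[Si](C)(C)C(C)(C)C)CCC(=O)OC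
F3 | step 13 | methyl (4S,5E,7Z,12R,14Z,17Z)-4-[(tert-butyldimethylsilyl)oxy]-12-hydroxy-10-iodo-9-oxoprosta-5,7,10,14,17-pentaenoate | CC/C=C\C/C=C\C[C@@]1(O)C=C(I)C(=O)/C1=C\C=C\[C@@H](O[Si](C)(C)C(C)(C)C)CCC(=O)OC
F4 | step 13 | methyl (4S,5E,7Z,12R,14Z,17Z)-4-[(tert-butyldimethylsilyl)oxy]-12-hydroxy-9-oxo-10-(trimethylstannyl)prosta-5,7,10,14,17-pentaenoate | CC/C=C\C/C=C\C[C@@]1(O)C=C([Sn](C)(C)C)C(=O)/C1=C\C=C\[C@@H](O[Si](C)(C)C(C)(C)C)CCC(=O)OC
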